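**Plan**

- Retrosynthesis: the indole N–SO2Ar and imide N–CH2Ar bonds are cut first (protecting groups). Then the maleimide ring is opened at C2–C3, C4–C5 and one N1–C(=O) bond into a diaryl alkyne, CO and an isocyanate. Finally the alkyne is cut at the indole C3–C(sp) bond.
- Enabling feature: in the maleimide ring (N1, C2, C3, C4, C5) the C3=C4 bond carries the indol-3-yl and imidazol-5-yl groups, each olefinic carbon bears one C=O, and the two carbonyls are bridged by N1. This is an alkyne plus CO plus R–N=C=O.
- Forward: 6-bromoindole is iodinated at C3 and N-tosylated in one flask, then joined to 5-ethynyl-1-methylimidazole by Sonogashira coupling.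
- The maleimide, the only ring made, is then closed by Ru3(CO)12-catalysed (2+2+1) cyclocoupling with CO and 2,4-dimethoxybenzyl isocyanate. Acid removes the benzyl group and fluoride removes the tosyl group.
- Stereochemistry: the target has no stereocentre. The cis arrangement of the two carbonyl carbons on C3=C4 follows from syn addition across the alkyne and is locked by the ring.

Key step: step 3

Remark: 6-bromoindole, 5-ethynyl-1-methylimidazole and 2,4-dimethoxybenzyl isocyanate are taken as purchased; the isocyanate is used dry, since water or amine would convert it into ureas.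

**Step 1**
Reactants: 1 6-bromoindole
Product: 3 6-bromo-3-iodo-1-(4-methylphenylsulfonyl)-1H-indole, via 6-bromo-3-iodo-1H-indole 2 (not isolated)
Conditions: I2 (1.05 equiv), KOH (4 equiv), DMF, 20 °C, dark; then TsCl (1.5 equiv), 0 → 20 °C; aq Na2S2O3 work-up
Reagents that add atoms: iodine, II; 4-methylbenzenesulfonyl chloride (TsCl), Cc1ccc(S(=O)(=O)Cl)cc1
Why: Electrophilic aromatic iodination of the potassium indolide occurs at C3, the most nucleophilic ring position, and the labile 3-iodoindole is N-sulfonylated in the same flask, the electron-withdrawing sulfonyl group stabilising the C–I bond for the coupling.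

**Step 2**
Reactants: 3 6-bromo-3-iodo-1-(4-methylphenylsulfonyl)-1H-indole; 4 5-ethynyl-1-methyl-1H-imidazole
Product: 5 6-bromo-3-[(1-methyl-1H-imidazol-5-yl)ethynyl]-1-(4-methylphenylsulfonyl)-1H-indole
Conditions: Pd(PPh3)2Cl2 (3 mol %), CuI (5 mol %), Et3N, THF, degassed, 20 → 40 °C
Reagents that add atoms: none
Why: Sonogashira coupling, in which zerovalent palladium inserts into the C3–I bond far faster than into the C6–Br bond at this temperature, so the copper acetylide of 4 is delivered only to C3.

**Step 3**
Reactants: 5 6-bromo-3-[(1-methyl-1H-imidazol-5-yl)ethynyl]-1-(4-methylphenylsulfonyl)-1H-indole; 6 2,4-dimethoxybenzyl isocyanate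
Product: 7 3-[6-bromo-1-(4-methylphenylsulfonyl)-1H-indol-3-yl]-1-(2,4-dimethoxybenzyl)-4-(1-methyl-1H-imidazol-5-yl)-1H-pyrrole-2,5-dione
Conditions: Ru3(CO)12 (5 mol %), CO (1 atm), mesitylene, 130 °C; 6 (2.5 equiv) added over several hours
Reagents that add atoms: carbon monoxide, [C-]#[O+]
Why: On zerovalent ruthenium formed from Ru3(CO)12 the alkyne and the C=N bond of the isocyanate should couple oxidatively to a five-membered azaruthenacycle (Ru–C=C–C(=O)–N), which takes up CO by migratory insertion and then collapses by reductive elimination. The closest known reaction type is the Ru3(CO)12-catalysed (2+2+1) cocyclisation of internal dialkyl or diaryl alkynes with aryl or alkyl isocyanates and CO to tetrasubstituted maleimides, applied here to a heteroaryl-substituted alkyne. The maleimide ring, the only ring formed, closes in that final reductive elimination from the CO-expanded ruthenacycle, so both ring C–C(=O) bonds and one N–C(=O) bond are made on the metal template. No stereocentre is created; syn addition across the alkyne places the two carbonyl carbons cis on C3=C4, and the unsymmetrical alkyne raises no regiochemical question because each alkyne carbon ends up bonded to one carbonyl. The step needs chemoselectivity for the alkyne over the aryl C–Br bond, into which ruthenium carbonyl under CO is not expected to insert at 130 °C, and cross-selectivity over isocyanate trimerisation and alkyne–alkyne–CO coupling, which slow addition of an excess of the weakly electrophilic benzylic isocyanate and the bulk of the diaryl alkyne should secure. The N-sulfonyl group keeps the indole nitrogen from adding to the isocyanate, and the CO atmosphere competes with the imidazole N3 for ruthenium.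

**Step 4**
Reactants: 7 3-[6-bromo-1-(4-methylphenylsulfonyl)-1H-indol-3-yl]-1-(2,4-dimethoxybenzyl)-4-(1-methyl-1H-imidazol-5-yl)-1H-pyrrole-2,5-dione
Product: 8 3-[6-bromo-1-(4-methylphenylsulfonyl)-1H-indol-3-yl]-4-(1-methyl-1H-imidazol-5-yl)-1H-pyrrole-2,5-dione
Conditions: CF3CO2H, anisole (10 equiv), 70 °C; aq NaHCO3 work-up
Reagents that add atoms: none
Why: Acidolysis of the imide N–benzyl bond gives the resonance-stabilised 2,4-dimethoxybenzyl cation, which anisole captures by Friedel–Crafts alkylation, while the N-sulfonylated indole is too deactivated to be benzylated and the sulfonamide, aryl bromide and maleimide are inert to the acid.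

**Step 5**
Reactants: 8 3-[6-bromo-1-(4-methylphenylsulfonyl)-1H-indol-3-yl]-4-(1-methyl-1H-imidazol-5-yl)-1H-pyrrole-2,5-dione
Product: 9 didemnimide D, 3-(6-bromo-1H-indol-3-yl)-4-(1-methyl-1H-imidazol-5-yl)-1H-pyrrole-2,5-dione
Conditions: Bu4NF (1 M in THF, 4 equiv), THF, 60 °C; then AcOH, pH 7 buffer
Reagents that add atoms: none
Why: Fluoride-induced N-desulfonylation, in which fluoride first deprotonates the imide (its anion resists nucleophilic ring opening) and then attacks the sulfonyl sulfur to release the maleimide-conjugated indolide, with acidification returning the neutral imide and indole.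

**Compound list**

1 | 6-bromoindole | Brc1ccc2cc[nH]c2c1 | starting material
2 | 6-bromo-3-iodo-1H-indole | Brc1ccc2c(I)c[nH]c2c1 | intermediate
3 | 6-bromo-3-iodo-1-(4-methylphenylsulfonyl)-1H-indole | Cc1ccc(S(=O)(=O)n2cc(I)c3ccc(Br)cc32)cc1 | intermediate
4 | 5-ethynyl-1-methyl-1H-imidazole | C#Cc1cncn1C | starting material
5 | 6-bromo-3-[(1-methyl-1H-imidazol-5-yl)ethynyl]-1-(4-methylphenylsulfonyl)-1H-indole | Cn1cncc1C#Cc1cn(S(=O)(=O)c2ccc(C)cc2)c2cc(Br)ccc12 | intermediate
6 | 2,4-dimethoxybenzyl isocyanate | COc1ccc(CN=C=O)c(OC)c1 | starting material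
7 | 3-[6-bromo-1-(4-methylphenylsulfonyl)-1H-indol-3-yl]-1-(2,4-dimethoxybenzyl)-4-(1-methyl-1H-imidazol-5-yl)-1H-pyrrole-2,5-dione | Cn1cncc1C1=C(c2cn(S(=O)(=O)c3ccc(C)cc3)c3cc(Br)ccc23)C(=O)N(Cc2ccc(OC)cc2OC)C1=O | intermediate
8 | 3-[6-bromo-1-(4-methylphenylsulfonyl)-1H-indol-3-yl]-4-(1-methyl-1H-imidazol-5-yl)-1H-pyrrole-2,5-dione | Cn1cncc1C1=C(c2cn(S(=O)(=O)c3ccc(C)cc3)c3cc(Br)ccc23)C(=O)NC1=O | intermediate
9 | didemnimide D, 3-(6-bromo-1H-indol-3-yl)-4-(1-methyl-1H-imidazol-5-yl)-1H-pyrrole-2,5-dione | Cn1cncc1C1=C(c2c[nH]c3cc(Br)ccc23)C(=O)NC1=O | target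

**Step count**

Total: 5 steps. Longest linear sequence: 5 steps (1 → 9).

**Steps most likely to fail**

Step 3. The imidazole N3 lone pair may bind ruthenium and stop turnover. The same nitrogen may trigger cyclotrimerisation of the isocyanate, and two alkynes may couple with CO to a cyclopentadienone instead of cross-coupling. The fallback sets out from 1 and returns at 9, building the maleimide by a Perkin-type condensation instead of a carbonylative cyclocoupling. 6-Bromoindole 1 is acylated at C3 with oxalyl chloride (Et2O, 0 °C) to 2-(6-bromo-1H-indol-3-yl)-2-oxoacetyl chloride F1, which is quenched with methanol to methyl 2-(6-bromo-1H-indol-3-yl)-2-oxoacetate F2. Commercial 2-(1-methyl-1H-imidazol-5-yl)acetonitrile is hydrated (H2O2, K2CO3, DMSO, Radziszewski conditions) to 2-(1-methyl-1H-imidazol-5-yl)acetamide F3. The ester and the amide are then condensed with KOtBu in THF (0 → 20 °C), followed by conc. HCl to complete the dehydration, which should give didemnimide D 9 without protecting groups.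

Step 4. Ionisation of the imide N–benzyl bond may be slow, because an imide is a poor proton acceptor, and the benzyl cation may return to the substrate by Friedel–Crafts alkylation. The fallback sets out from 7 and returns at 9, exchanging the imide nitrogen by way of the anhydride. Heating 7 with KOH in EtOH/H2O at reflux should open the imide to the dicarboxylate, release 2,4-dimethoxybenzylamine and cleave the N-sulfonyl group in the same operation. Acidification with aq HCl closes 3-(6-bromo-1H-indol-3-yl)-4-(1-methyl-1H-imidazol-5-yl)furan-2,5-dione F4. Treatment with HN(SiMe3)2 and MeOH in DMF at 20 °C then converts the anhydride into the N–H imide 9, so steps 4 and 5 are both bypassed.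

Step 5. Deprotonation of the imide comes first, and the resulting anion donates into the maleimide, so the indolide becomes a poorer leaving group and N–S cleavage may stall. Forcing the reaction invites ring opening of the imide by hydroxide from wet fluoride. The fallback sets out from 7 and returns at 9, reversing the order of the two deprotections so that the sulfonyl group leaves while the imide is still neutral. With Bu4NF in THF at 20 °C, 7 should give 3-(6-bromo-1H-indol-3-yl)-1-(2,4-dimethoxybenzyl)-4-(1-methyl-1H-imidazol-5-yl)-1H-pyrrole-2,5-dione F5, its sulfonamide being activated by conjugation with the uncharged maleimide. CF3CO2H/anisole at 70 °C then removes the benzyl group to give 9, ending the route under acidic conditions that the maleimide tolerates.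

**Further compounds**

F1 | step 3 | 2-(6-bromo-1H-indol-3-yl)-2-oxoacetyl chloride | O=C(Cl)C(=O)c1c[nH]c2cc(Br)ccc12
F2 | step 3 | methyl 2-(6-bromo-1H-indol-3-yl)-2-oxoacetate | COC(=O)C(=O)c1c[nH]c2cc(Br)ccc12
F3 | step 3 | 2-(1-methyl-1H-imidazol-5-yl)acetamide | Cn1cncc1CC(N)=O
F4 | step 4 | 3-(6-bromo-1H-indol-3-yl)-4-(1-methyl-1H-imidazol-5-yl)furan-2,5-dione | Cn1cncc1C1=C(c2c[nH]c3cc(Br)ccc23)C(=O)OC1=O
F5 | step 5 | 3-(6-bromo-1H-indol-3-yl)-1-(2,4-dimethoxybenzyl)-4-(1-methyl-1H-imidazol-5-yl)-1H-pyrrole-2,5-dione | Cn1cncc1C1=C(c2c[nH]c3cc(Br)ccc23)C(=O)N(Cc2ccc(OC)cc2OC)C1=O
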